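I started from amounts. Here is what stood in the flasks, what the midnight run showed, and what was asked.

all flasks: substrate 0.061 M
- midnight: other conformer 0.10 equiv; the very flask that is asked about, followed so far
- flask: other conformer 0.100 equiv; time 15 h

- midnight (time / h: target / %, isomer of the product / %): 1.00: 29.9, 12.5; 2.00: 39.6, 14.4; 3.00: 42.9, 15.4; 4.00: 43.2, 17.8; 5.00: 42.8, 19.2; 6.00: 41.9, 20.8

(each reading ± 0.5 percentage points)



1. ratio of target to isomer of the product at 6.0 s
2. ratio of target to isomer of the product at 10 min
3. ratio of target to isomer of the product at 15 h

In the midnight run, isomer of the product stood at 12.5% after 1.00 h, while the last hour added 1.6 percentage points. So I suspected an early burst (a burst phase) in which the other conformer turns into isomer. I called the part of the charge that came in as other conformer, equivalents over one plus equivalents, the burst share: 9.09%.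

But that was a suspicion, so I ran the later isomer readings back in a straight line:

isomer at zero time = 10.0%, give or take 1.1 points

The gap to the burst share is smaller than that scatter, so I took the burst share as the base of the later isomer line and reckoned with the slow rise above it:

isomer at 15 h = burst share + hourly rise × time = 36.1%

target at 15 h, its late fall carried on = 36.0%

ratio = 0.997

Could the charge feed such long lines? Yes, they leave 27.9% unseen. At 10 min the target's rise, fitted to its 43.2% reading, gave 7.70% against 9.39% of isomer, a ratio of 0.820. The objection is that no reading shows the burst finished by then, so I held this as a low figure. At 6.0 s I committed to no number of my own: the readings start at 1.00 h, and I read no speed of the burst from them.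

The forecast said 0.4, 0.95 and 1.1, calling the first “very uncertain”.

The flask gave 0.0705, 0.924 and 1.04.

    substrate ⇌ other conformer (K = 1.00, k = 1.60 × 10⁻⁵ s⁻¹)
    substrate ⇌ target (K = 1.50, k = 2.00 × 10⁻⁴ s⁻¹)
    other conformer → isomer of the product (k = 0.0310 s⁻¹)
    2 substrate → self-condensation product (k = 1.30 × 10⁻⁵ M⁻¹ s⁻¹)
    substrate ⇌ dormant form (K = 0.360, k = 3.40 × 10⁻⁴ s⁻¹)

At 15.0 h this flask held 33.7% of isomer, which leaves 25 points above its burst share. The neighbour flask, charged with 0.0600 equiv of other conformer, had a burst share of 5.66%. Adding the same slow isomer gave 30.3% for it, and at 15.0 h it held 31.2% of isomer beside 36.3% of target, a ratio of 1.16.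

The data stem from a simulated flask with constants of no real substance; scatter was added.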